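**Plan**

- Retrosynthesis: C2–Br and C3–S are cut last (electrophilic substitution on the pyrrole ring), C4–Br and C6–Br are traced back to C–Si bonds, and the benzene ring is cut at C3a–C7a, C4–C5 and C6–C7 into three alkynes.
- Enabling feature: the benzo carbons form three two-carbon units (C7a/C7 with N1 on C7a, C3a/C4 with the C3 methylene on C3a, and C5/C6), and the benzo bromines sit meta at C4 and C6, so one silyl group on each of two alkynes can mark both sites.
- Forward: a tosylamide chain is made (Mitsunobu alkylation, Boc removal) and the N-ethynyl group is installed from trichloroethylene. One (2+2+2) cycloaddition with ethynyltrimethylsilane then closes the five-membered ring and the benzene ring together.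
- Endgame: double ipso-bromodesilylation, dehydrogenation to the indole, detosylation, C3 sulfenylation, C2 bromination.
- Stereochemistry: the target has no stereocentre; the only stereo-element on the way, the E alkene of dichlorovinyl amide 7, is erased in step 4.

Key step: step 5

Remark: indole numbering is used throughout, also for the atoms of open-chain precursors ("future C7"); tosyl means 4-methylbenzenesulfonyl.

**Step 1**
Reactants: 1 4-(trimethylsilyl)but-3-yn-1-ol; 2 tert-butyl N-tosylcarbamate
Product: 3 tert-butyl N-tosyl-N-[4-(trimethylsilyl)but-3-yn-1-yl]carbamate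
Conditions: PPh3, DIAD, THF, 0 °C to rt
Reagents that add atoms: none
Why: A Mitsunobu reaction of a primary alcohol with an acidic N-acyl sulfonamide should give clean mono-N-alkylation, avoiding the over-alkylation and enyne-forming elimination that a homopropargylic sulfonate would risk.

**Step 2**
Reactants: 3 tert-butyl N-tosyl-N-[4-(trimethylsilyl)but-3-yn-1-yl]carbamate
Product: 4 4-methyl-N-[4-(trimethylsilyl)but-3-yn-1-yl]benzenesulfonamide
Conditions: TFA, CH2Cl2, 0 °C to rt
Reagents that add atoms: none
Why: Acidolysis of the tert-butyl carbamate frees the secondary sulfonamide, and the alkynylsilane tolerates short exposure to TFA, whereas basic or fluoride conditions would cleave it.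

**Step 3**
Reactants: 4 4-methyl-N-[4-(trimethylsilyl)but-3-yn-1-yl]benzenesulfonamide; 5 trichloroethylene
Product: 7 (E)-N-(1,2-dichlorovinyl)-4-methyl-N-[4-(trimethylsilyl)but-3-yn-1-yl]benzenesulfonamide, via dichloroacetylene 6 (not isolated)
Conditions: Cl2C=CHCl (1.2 equiv), Cs2CO3 (1.5 equiv), dry DMF, 50 °C
Reagents that add atoms: none
Why: Base-induced loss of HCl from trichloroethylene gives dichloroacetylene in the flask, and anti addition of the sulfonamide anion to it (amide dichlorovinylation) is an established entry to ynamides from secondary sulfonamides; the carbonate is kept dry to spare the alkynylsilane.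

**Step 4**
Reactants: 7 (E)-N-(1,2-dichlorovinyl)-4-methyl-N-[4-(trimethylsilyl)but-3-yn-1-yl]benzenesulfonamide
Product: 10 N-ethynyl-4-methyl-N-[4-(trimethylsilyl)but-3-yn-1-yl]benzenesulfonamide, via N-chloroethynyl sulfonamide 8 (not isolated), via lithium ynamide acetylide 9 (not isolated)
Conditions: PhLi (2.3 equiv), THF, −78 to −20 °C; then H2O, −78 °C to rt
Reagents that add atoms: none
Why: Dehydrochlorination to the chloroynamide, chlorine–lithium exchange and protonation should give the terminal ynamide without touching the C-silyl alkyne, which a route through a silyl-capped ynamide and fluoride would also desilylate.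

**Step 5**
Reactants: 10 N-ethynyl-4-methyl-N-[4-(trimethylsilyl)but-3-yn-1-yl]benzenesulfonamide; 11 ethynyltrimethylsilane
Product: 12 1-tosyl-4,6-bis(trimethylsilyl)indoline
Conditions: Cp*RuCl(cod) (5 mol %), 11 (4 equiv), ClCH2CH2Cl, rt, slow addition of 10
Reagents that add atoms: none
Why: After loss of cod the divalent ruthenium centre binds both alkynes of 10, and oxidative cyclization gives a ruthenacyclopentadiene (formally tetravalent ruthenium, with biscarbene character) in which C3a–C7a is formed and the five-membered ring N1–C2–C3–C3a–C7a is closed across the three-atom tether. Ethynyltrimethylsilane then adds at the unsubstituted ruthenium-bound carbon (future C7) to form C6–C7, and reductive elimination forms C4–C5 and closes the benzene ring, so the step is a metal-catalysed (2+2+2) alkyne cyclotrimerization. The closest known reactions are the cyclotrimerizations of 1,6-diynes, including N-sulfonyl ynamide diynes, with terminal alkynes under Cp*RuCl(cod) or RhCl(PPh3)3, which give indolines and favour the meta isomer with the ruthenium catalyst. No stereocentre is formed. The step needs cross- over homo-trimerization and 4,6- over 4,5-regiochemistry: the silyl cap on the butynyl terminus slows self-coupling of 10, slow addition of 10 to excess 11 keeps the diyne concentration low, and the incoming silyl group should settle next to the unhindered C7–H because the alternative places two trimethylsilyl groups ortho to each other.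

**Step 6**
Reactants: 12 1-tosyl-4,6-bis(trimethylsilyl)indoline
Product: 14 4,6-dibromo-1-tosylindoline, via 6-bromo-1-tosyl-4-(trimethylsilyl)indoline 13 (not isolated)
Conditions: Br2 (2.2 equiv), CH2Cl2, 0 °C to rt, dark
Reagents that add atoms: bromine, BrBr
Why: Electrophilic ipso-bromodesilylation should occur at each silyl-bearing carbon through a β-silyl-stabilised arenium ion, while the nitrogen-activated C–H sites are shielded (C5 between the two C4/C6 substituents, C7 between the sulfonyl group and the C6 substituent); the less hindered C6 silyl group is assumed to leave first.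

**Step 7**
Reactants: 14 4,6-dibromo-1-tosylindoline
Product: 15 4,6-dibromo-1-tosyl-1H-indole
Conditions: DDQ (2.5 equiv), PhCl, 120 °C
Reagents that add atoms: none
Why: DDQ dehydrogenation (hydride abstraction at C3 or C2, then proton loss) is the usual aromatization of N-sulfonyl indolines, and it is placed after the bromination because the indole C2–C3 bond would not survive bromine.

**Step 8**
Reactants: 15 4,6-dibromo-1-tosyl-1H-indole
Product: 16 4,6-dibromo-1H-indole
Conditions: Cs2CO3 (3 equiv), THF/MeOH 2:1, rt to 60 °C
Reagents that add atoms: none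
Why: An N-sulfonyl indole has an indolide leaving group, so methanolysis of the S–N bond under carbonate should proceed without harm to the aryl bromides, which a reductive detosylation at the indoline stage would endanger.

**Step 9**
Reactants: 16 4,6-dibromo-1H-indole
Product: 17 4,6-dibromo-3-(methylsulfanyl)-1H-indole
Conditions: MeSSMe (0.55 equiv), SO2Cl2 (0.55 equiv), CH2Cl2, −20 °C; then 16, −78 to 0 °C; aq. NaHCO3 quench
Reagents that add atoms: dimethyl disulfide, CSSC (delivered as methanesulfenyl chloride, CSCl, made from it in the flask)
Why: Electrophilic sulfenylation of an N–H indole by a sulfenyl chloride should go to C3, the most nucleophilic position, and the low temperature and bicarbonate quench guard against acid-promoted migration of the sulfanyl group to C2.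

**Step 10**
Reactants: 17 4,6-dibromo-3-(methylsulfanyl)-1H-indole
Product: 18 2,4,6-tribromo-3-(methylsulfanyl)-1H-indole
Conditions: NBS (1.0 equiv), dry CH2Cl2, −20 to 0 °C, dark
Reagents that add atoms: N-bromosuccinimide, O=C1CCC(=O)N1Br
Why: With C3 blocked and the benzo ring deactivated by two bromines, NBS should brominate C2 (attack at C3 or sulfur, bromine shift to C2, proton loss), as is known for 3-substituted indoles; one equivalent and exclusion of water limit sulfoxide formation.

**Compound list**

1 | 4-(trimethylsilyl)but-3-yn-1-ol | C[Si](C)(C)C#CCCO | starting material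
2 | tert-butyl N-tosylcarbamate | Cc1ccc(cc1)S(=O)(=O)NC(=O)OC(C)(C)C | starting material
3 | tert-butyl N-tosyl-N-[4-(trimethylsilyl)but-3-yn-1-yl]carbamate | Cc1ccc(cc1)S(=O)(=O)N(CCC#C[Si](C)(C)C)C(=O)OC(C)(C)C | intermediate
4 | 4-methyl-N-[4-(trimethylsilyl)but-3-yn-1-yl]benzenesulfonamide | Cc1ccc(cc1)S(=O)(=O)NCCC#C[Si](C)(C)C | intermediate
5 | trichloroethylene | ClC=C(Cl)Cl | starting material
6 | dichloroacetylene (formed in the flask, not isolated) | ClC#CCl | intermediate
7 | (E)-N-(1,2-dichlorovinyl)-4-methyl-N-[4-(trimethylsilyl)but-3-yn-1-yl]benzenesulfonamide | Cl/C=C(/Cl)N(CCC#C[Si](C)(C)C)S(=O)(=O)c1ccc(C)cc1 | intermediate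
8 | N-(chloroethynyl)-4-methyl-N-[4-(trimethylsilyl)but-3-yn-1-yl]benzenesulfonamide (not isolated) | ClC#CN(CCC#C[Si](C)(C)C)S(=O)(=O)c1ccc(C)cc1 | intermediate
9 | N-(lithioethynyl)-4-methyl-N-[4-(trimethylsilyl)but-3-yn-1-yl]benzenesulfonamide (not isolated) | [Li]C#CN(CCC#C[Si](C)(C)C)S(=O)(=O)c1ccc(C)cc1 | intermediate
10 | N-ethynyl-4-methyl-N-[4-(trimethylsilyl)but-3-yn-1-yl]benzenesulfonamide | C#CN(CCC#C[Si](C)(C)C)S(=O)(=O)c1ccc(C)cc1 | intermediate
11 | ethynyltrimethylsilane | C#C[Si](C)(C)C | starting material
12 | 1-tosyl-4,6-bis(trimethylsilyl)indoline | Cc1ccc(cc1)S(=O)(=O)N1CCc2c([Si](C)(C)C)cc([Si](C)(C)C)cc21 | intermediate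
13 | 6-bromo-1-tosyl-4-(trimethylsilyl)indoline (not isolated) | Cc1ccc(cc1)S(=O)(=O)N1CCc2c([Si](C)(C)C)cc(Br)cc21 | intermediate
14 | 4,6-dibromo-1-tosylindoline | Cc1ccc(cc1)S(=O)(=O)N1CCc2c(Br)cc(Br)cc21 | intermediate
15 | 4,6-dibromo-1-tosyl-1H-indole | Cc1ccc(cc1)S(=O)(=O)n1ccc2c(Br)cc(Br)cc21 | intermediate
16 | 4,6-dibromo-1H-indole | Brc1cc(Br)c2cc[nH]c2c1 | intermediate
17 | 4,6-dibromo-3-(methylsulfanyl)-1H-indole | CSc1c[nH]c2cc(Br)cc(Br)c12 | intermediate
18 | 2,4,6-tribromo-3-(methylsulfanyl)-1H-indole | CSc1c(Br)[nH]c2cc(Br)cc(Br)c12 | target

**Totals**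

Total step count: 10. Longest linear sequence: 10 steps (1 to 18).

**Steps most likely to fail**

Step 5. The bulky silylacetylene may enter the ruthenacycle too slowly, so that 10 couples with itself, or it may enter in the wrong orientation and erode the 4,6-selectivity. The fallback sets out from 10 and replaces the third alkyne by 2-ethynyl-4,4,5,5-tetramethyl-1,3,2-dioxaborolane, a smaller, electron-poor terminal alkyne that is a proven partner in Cp*RuCl(cod) cyclotrimerizations and enters meta to a diyne substituent. The same three bonds form and should give 6-(4,4,5,5-tetramethyl-1,3,2-dioxaborolan-2-yl)-1-tosyl-4-(trimethylsilyl)indoline F1. Bromodeboronation of F1 with CuBr2 in MeOH/H2O at 80 °C should give 13, here isolated, where the route is rejoined; one equivalent of Br2 in CH2Cl2 then replaces the remaining silyl group to give 14.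

Step 6. Bromine may attack the nitrogen-activated C–H positions (C5, C7) in competition with ipso substitution, the second substitution may stall on the deactivated ring, or adventitious HBr may cause protodesilylation. The fallback sets out from 12 and uses silicon–boron exchange, which can only occur at carbons that carry silicon. BBr3 in CH2Cl2 (0 °C to rt) should give 4,6-bis(dibromoboranyl)-1-tosylindoline F2 in the flask. Pinacol and Et3N convert it into 4,6-bis(4,4,5,5-tetramethyl-1,3,2-dioxaborolan-2-yl)-1-tosylindoline F3, and CuBr2 in MeOH/H2O at 80 °C should give 14, where the route is rejoined.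

Step 7. Hydride abstraction from the electron-poor dibromo N-sulfonyl indoline may be too slow, and prolonged heating with DDQ may lead to decomposition. The fallback sets out from 14 and replaces the hydride abstraction by a radical halogenation and elimination. Benzylic bromination (NBS, AIBN cat., PhCF3, 80 °C) should give racemic 3,4,6-tribromo-1-tosylindoline F4, and E2 elimination of HBr with DBU in THF at rt should give 15, where the route is rejoined.

**Further compounds**

F1 | step 5 | 6-(4,4,5,5-tetramethyl-1,3,2-dioxaborolan-2-yl)-1-tosyl-4-(trimethylsilyl)indoline | Cc1ccc(cc1)S(=O)(=O)N1CCc2c([Si](C)(C)C)cc(B3OC(C)(C)C(C)(C)O3)cc21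
F2 | step 6 | 4,6-bis(dibromoboranyl)-1-tosylindoline | Cc1ccc(cc1)S(=O)(=O)N1CCc2c(B(Br)Br)cc(B(Br)Br)cc21
F3 | step 6 | 4,6-bis(4,4,5,5-tetramethyl-1,3,2-dioxaborolan-2-yl)-1-tosylindoline | Cc1ccc(cc1)S(=O)(=O)N1CCc2c(B3OC(C)(C)C(C)(C)O3)cc(B3OC(C)(C)C(C)(C)O3)cc21
F4 | step 7 | 3,4,6-tribromo-1-tosylindoline (racemic) | Cc1ccc(cc1)S(=O)(=O)N1CC(Br)c2c(Br)cc(Br)cc21
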